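**Strategy.** The dihydropyranone ring (O1, C2 carbonyl, C3 to C6, C6 the carbinol) is cut at C5–C6 and at C2–C3. It then falls apart into an enal (C6 with its side chain), carbon monoxide (C2) and a three-carbon unit hidden in a 2-boryl-1,3-diene. In one flask the diene boronate adds through its vinyl terminus to the aldehyde under a chiral phosphoric acid (C5–C6, S centre at C6) to give a 3,4-dienol. Ru3(CO)12 under CO then stitches C2 between O1 and the central allene carbon (C2–C3). The step exploits the 1,5 relation of O1 and C3, and the fact that the first CH2 of the 4-methylpent-3-enyl group on C3 can be the far allene carbon.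

Key step: step 10

Assumption: the (S)-acid is taken to direct attack to the Si face of the enal carbonyl, by analogy with allyl- and allenylboronate additions in which the (R)-acid gives R carbinols from aryl and alkenyl aldehydes; if the sense were opposite, the (R)-acid would be used.

**Enal fragment**

Step 1
Reactants: 1 (Z)-3-methylpent-2-en-4-yn-1-ol
Product: 2 (Z)-tert-butyldimethyl[(3-methylpent-2-en-4-yn-1-yl)oxy]silane
Conditions: TBSCl, imidazole, CH2Cl2, 0 °C to rt
Reagents that add atoms: tert-butyldimethylsilyl chloride, CC(C)(C)[Si](C)(C)Cl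
Why: Silyl ether formation masks the primary allylic alcohol, which would otherwise be oxidised in step 6 and interfere with the ruthenium stage of step 10.

Step 2
Reactants: 2 (Z)-tert-butyldimethyl[(3-methylpent-2-en-4-yn-1-yl)oxy]silane
Product: 3 (Z)-tert-butyldimethyl[(3-methylpenta-2,4-dien-1-yl)oxy]silane
Conditions: H2 (1 atm), Pd on CaCO3 poisoned with Pb(OAc)2 (Lindlar catalyst), quinoline, hexane, 0 °C
Reagents that add atoms: none
Why: Lindlar semi-hydrogenation should stop at the vinyl group, and the existing Z trisubstituted alkene is not touched.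

Step 3
Reactants: 3 (Z)-tert-butyldimethyl[(3-methylpenta-2,4-dien-1-yl)oxy]silane; 4 bromoethene
Product: 6 (Z)-tert-butyldimethyl[(3-methylhepta-2,6-dien-1-yl)oxy]silane, via alkyl-9-BBN borane 5 (not isolated)
Conditions: (9-BBN)2, THF, 0 °C to rt; then 4, Pd(dppf)Cl2 (5 mol %), K3PO4 (3 M in water), THF/DMF, 50 °C
Reagents that add atoms: none
Why: 9-BBN should hydroborate only the monosubstituted vinyl terminus (anti-Markovnikov), and the B-alkyl Suzuki–Miyaura coupling then joins the sp3 carbon to the vinyl group.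

Step 4
Reactants: 6 (Z)-tert-butyldimethyl[(3-methylhepta-2,6-dien-1-yl)oxy]silane; 7 2-methylidenepropane-1,3-diyl diacetate
Product: 8 2-[(Z)-6-(tert-butyldimethylsilyloxy)-4-methylhex-4-en-1-ylidene]propane-1,3-diyl diacetate
Conditions: second-generation Grubbs catalyst (5 mol %), 7 (4 equiv), CH2Cl2, 40 °C
Reagents that add atoms: none
Why: Olefin cross-metathesis of a terminal alkene with an excess of a symmetrical 1,1-disubstituted alkene gives a trisubstituted alkene with no E/Z question, and the hindered trisubstituted allylic-ether alkene should not take part.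

Step 5
Reactants: 8 2-[(Z)-6-(tert-butyldimethylsilyloxy)-4-methylhex-4-en-1-ylidene]propane-1,3-diyl diacetate
Product: 9 [(2Z,6Z)-8-(tert-butyldimethylsilyloxy)-2-(hydroxymethyl)-6-methylocta-2,6-dien-1-yl] acetate
Conditions: lipase (triacylglycerol hydrolase) from Burkholderia cepacia, phosphate buffer (pH 7)/acetone, 25 °C, stopped at one ester cleaved
Reagents that add atoms: none
Why: Lipase-catalysed regioselective ester hydrolysis should cleave the less hindered acetate trans to the alkyl chain, as is known for 2-alkylidenepropane-1,3-diyl diacetates, so the acetate cis to the chain stays.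

Step 6
Reactants: 9 [(2Z,6Z)-8-(tert-butyldimethylsilyloxy)-2-(hydroxymethyl)-6-methylocta-2,6-dien-1-yl] acetate
Product: 10 [(2E,6Z)-8-(tert-butyldimethylsilyloxy)-2-formyl-6-methylocta-2,6-dien-1-yl] acetate
Conditions: MnO2, CH2Cl2, rt
Reagents that add atoms: none
Why: MnO2 oxidation of the allylic alcohol gives the enal with retention of geometry, the formyl group trans to the chain, which is also the more stable isomer.

**Dienylboronate fragment**

Step 7
Reactants: 11 1-bromo-3-methylbut-2-ene; 12 ethynylmagnesium bromide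
Product: 13 5-methylhex-4-en-1-yne
Conditions: CuCl (5 mol %), THF, 0 to 50 °C
Reagents that add atoms: none
Why: Copper-catalysed coupling of an allylic bromide with an alkynyl Grignard reagent should give the linear skipped enyne by attack at the unsubstituted allyl terminus.

Step 8
Reactants: 13 5-methylhex-4-en-1-yne
Product: 14 4,4,5,5-tetramethyl-2-(5-methylhex-4-en-1-yn-1-yl)-1,3,2-dioxaborolane
Conditions: n-BuLi, THF, −78 °C; 2-isopropoxy-4,4,5,5-tetramethyl-1,3,2-dioxaborolane; then HCl in Et2O, −78 °C to rt
Reagents that add atoms: 2-isopropoxy-4,4,5,5-tetramethyl-1,3,2-dioxaborolane, CC(C)OB1OC(C)(C)C(C)(C)O1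
Why: Borylation of the lithium acetylide and acid collapse of the ate complex is the standard route to alkynyl pinacol boronates.

Step 9
Reactants: 14 4,4,5,5-tetramethyl-2-(5-methylhex-4-en-1-yn-1-yl)-1,3,2-dioxaborolane; 4 bromoethene
Product: 16 (E)-4,4,5,5-tetramethyl-2-(7-methylocta-1,3,6-trien-3-yl)-1,3,2-dioxaborolane, via geminal boryl zirconocene alkene 15 (not isolated)
Conditions: Cp2Zr(H)Cl, THF, rt; then 4, Pd(PPh3)4 (5 mol %), THF, 50 °C
Reagents that add atoms: none
Why: Hydrozirconation of an alkynylboronate places zirconium on the boron-bearing carbon by syn addition, and only the C–Zr bond should enter the Negishi-type coupling, so the boron position is fixed by mechanism; the alkene geometry does not matter later.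

**Union and completion**

Step 10
Reactants: 10 [(2E,6Z)-8-(tert-butyldimethylsilyloxy)-2-formyl-6-methylocta-2,6-dien-1-yl] acetate; 16 (E)-4,4,5,5-tetramethyl-2-(7-methylocta-1,3,6-trien-3-yl)-1,3,2-dioxaborolane
Product: 19 [(2E,6Z)-8-(tert-butyldimethylsilyloxy)-6-methyl-2-[(2S)-5-(4-methylpent-3-en-1-yl)-6-oxo-3,6-dihydro-2H-pyran-2-yl]octa-2,6-dien-1-yl] acetate, via pinacol borate ester 17 (not isolated), via homoallenic alcohol 18 (not isolated)
Conditions: (S)-TRIP (3,3′-bis(2,4,6-triisopropylphenyl)-1,1′-binaphthyl-2,2′-diyl hydrogen phosphate, 10 mol %), 4 Å MS, toluene, 0 °C to rt; then H2O (1.5 equiv), Et3N (2 equiv), Ru3(CO)12 (3 mol %), CO (10 atm), 1,4-dioxane, 100 °C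
Reagents that add atoms: carbon monoxide, [C-]#[O+]
Why: The phosphoric acid hydrogen-bonds to a boronate oxygen of 16 and to the formyl group of 10, and in a closed six-membered transition state the vinyl CH2 terminus of the diene attacks the Si face of the aldehyde while the C–B bond becomes the new allene (SE2′ dienylboration), which forms the C5–C6 bond and borate 17. Water frees allenol 18, whose O–H adds to ruthenium; CO insertion gives an alkoxycarbonyl ruthenium hydride, the acyl carbon then adds to the central allene carbon (C2–C3 bond), and hydride transfer to the far allene carbon releases 19 with that carbon as the first CH2 of the 4-methylpent-3-enyl chain. The closest known reaction types are the γ-selective carbonyl addition of 1,3-dien-2-ylboron reagents that gives β-allenyl carbinols, chiral phosphoric acid catalysed allyl- and allenylboration, and the Ru3(CO)12-catalysed cyclocarbonylation of 3,4-dienols to 5,6-dihydropyran-2-ones. The six-membered ring closes in a 6-exo-dig sense by acyl-metal addition to the sp carbon, the consumed π bond lying outside the ring, so the C3=C4 alkene is necessarily cis within the ring. The only stereocentre, C6, is set S in the boration stage by the chiral acid (catalyst control of the aldehyde face) and is not touched afterwards, while the allene axis is destroyed and need not be controlled. The step needs 1,2- over 1,4-addition and γ-attack of the diene, secured by the cyclic boron transition state, and it needs CO delivery to the central carbon with hydrogen delivery to the exocyclic terminus, secured by the O1–C6–C5–C4 tether that allows only the six-membered acyl transfer and by the conjugation gained in the ring.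

Step 11
Reactants: 19 [(2E,6Z)-8-(tert-butyldimethylsilyloxy)-6-methyl-2-[(2S)-5-(4-methylpent-3-en-1-yl)-6-oxo-3,6-dihydro-2H-pyran-2-yl]octa-2,6-dien-1-yl] acetate
Product: 20 [(2E,6Z)-8-hydroxy-6-methyl-2-[(2S)-5-(4-methylpent-3-en-1-yl)-6-oxo-3,6-dihydro-2H-pyran-2-yl]octa-2,6-dien-1-yl] acetate
Conditions: HF·pyridine, THF/pyridine, 0 °C
Reagents that add atoms: none
Why: Fluoride-mediated desilylation should cleave the primary silyl ether while the acetate, the unsaturated lactone and the C6 stereocentre stay intact.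

**Compound list**

1 | (Z)-3-methylpent-2-en-4-yn-1-ol | C#C/C(C)=C\CO | starting material
2 | (Z)-tert-butyldimethyl[(3-methylpent-2-en-4-yn-1-yl)oxy]silane | C#C/C(C)=C\CO[Si](C)(C)C(C)(C)C | intermediate
3 | (Z)-tert-butyldimethyl[(3-methylpenta-2,4-dien-1-yl)oxy]silane | C=C/C(C)=C\CO[Si](C)(C)C(C)(C)C | intermediate
4 | bromoethene | C=CBr | starting material
5 | 9-[(Z)-5-(tert-butyldimethylsilyloxy)-3-methylpent-3-en-1-yl]-9-borabicyclo[3.3.1]nonane | B1(CC/C(C)=C\CO[Si](C)(C)C(C)(C)C)C2CCCC1CCC2 | intermediate
6 | (Z)-tert-butyldimethyl[(3-methylhepta-2,6-dien-1-yl)oxy]silane | C=CCC/C(C)=C\CO[Si](C)(C)C(C)(C)C | intermediate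
7 | 2-methylidenepropane-1,3-diyl diacetate | C=C(COC(C)=O)COC(C)=O | starting material
8 | 2-[(Z)-6-(tert-butyldimethylsilyloxy)-4-methylhex-4-en-1-ylidene]propane-1,3-diyl diacetate | CC(=O)OCC(COC(C)=O)=CCC/C(C)=C\CO[Si](C)(C)C(C)(C)C | intermediate
9 | [(2Z,6Z)-8-(tert-butyldimethylsilyloxy)-2-(hydroxymethyl)-6-methylocta-2,6-dien-1-yl] acetate | CC(=O)OC/C(CO)=C\CC/C(C)=C\CO[Si](C)(C)C(C)(C)C | intermediate
10 | [(2E,6Z)-8-(tert-butyldimethylsilyloxy)-2-formyl-6-methylocta-2,6-dien-1-yl] acetate | CC(=O)OC/C(C=O)=C\CC/C(C)=C\CO[Si](C)(C)C(C)(C)C | intermediate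
11 | 1-bromo-3-methylbut-2-ene | CC(C)=CCBr | starting material
12 | ethynylmagnesium bromide | C#C[Mg]Br | starting material
13 | 5-methylhex-4-en-1-yne | C#CCC=C(C)C | intermediate
14 | 4,4,5,5-tetramethyl-2-(5-methylhex-4-en-1-yn-1-yl)-1,3,2-dioxaborolane | CC(C)=CCC#CB1OC(C)(C)C(C)(C)O1 | intermediate
15 | chlorobis(cyclopentadienyl)[(E)-5-methyl-1-(4,4,5,5-tetramethyl-1,3,2-dioxaborolan-2-yl)hexa-1,4-dien-1-yl]zirconium | CC(C)=CC/C=C(/[Zr](Cl)(C1C=CC=C1)C1C=CC=C1)B1OC(C)(C)C(C)(C)O1 | intermediate
16 | (E)-4,4,5,5-tetramethyl-2-(7-methylocta-1,3,6-trien-3-yl)-1,3,2-dioxaborolane | CC(C)=CC/C=C(/C=C)B1OC(C)(C)C(C)(C)O1 | intermediate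
17 | pinacol borate ester of 18 (O-boryl at the S carbinol, either allene-axis epimer) | CC(=O)OC/C(=C\CC/C(C)=C\CO[Si](C)(C)C(C)(C)C)[C@@H](OB1OC(C)(C)C(C)(C)O1)CC=C=CCC=C(C)C | intermediate
18 | [(2E,6Z)-8-(tert-butyldimethylsilyloxy)-2-[(1S)-1-hydroxy-8-methylnona-3,4,7-trien-1-yl]-6-methylocta-2,6-dien-1-yl] acetate | CC(=O)OC/C(=C\CC/C(C)=C\CO[Si](C)(C)C(C)(C)C)[C@@H](O)CC=C=CCC=C(C)C | intermediate
19 | [(2E,6Z)-8-(tert-butyldimethylsilyloxy)-6-methyl-2-[(2S)-5-(4-methylpent-3-en-1-yl)-6-oxo-3,6-dihydro-2H-pyran-2-yl]octa-2,6-dien-1-yl] acetate | CC(=O)OC/C(=C\CC/C(C)=C\CO[Si](C)(C)C(C)(C)C)[C@@H]1CC=C(CCC=C(C)C)C(=O)O1 | intermediate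
20 | [(2E,6Z)-8-hydroxy-6-methyl-2-[(2S)-5-(4-methylpent-3-en-1-yl)-6-oxo-3,6-dihydro-2H-pyran-2-yl]octa-2,6-dien-1-yl] acetate | CC(=O)OC/C(=C\CC/C(C)=C\CO)[C@@H]1CC=C(CCC=C(C)C)C(=O)O1 | target

**Count**

Total steps: 11. Longest linear sequence: 8 steps (1, 2, 3, 4, 5, 6, 10, 11); steps 7 to 9 make the boronate branch.

**Steps most likely to fail**

Step 10. The vinylic boronate may add too slowly, so that an uncatalysed background addition or heating erodes the facial control. In the ruthenium stage, hydrogen delivery to the ring carbon instead of the exocyclic terminus would give the exocyclic alkylidene lactone. Ionisation of the allylic acetate, acetyl migration to the C6 oxygen before carbonylation, or base-induced ring-opening elimination of the product may also intervene. The fallback sets out from 10 and builds the ring by allylation, ring-closing metathesis and a late C3 alkylation. (S)-TRIP-catalysed allylboration with allylboronic acid pinacol ester should give [(2E,6Z)-8-(tert-butyldimethylsilyloxy)-2-[(1S)-1-hydroxybut-3-en-1-yl]-6-methylocta-2,6-dien-1-yl] acetate F1. Acylation with acryloyl chloride and Et3N should give the acrylate F2. Ring-closing metathesis with the second-generation Grubbs catalyst should give the C3-unsubstituted dihydropyranone F3. Iodination at C3 with I2 and pyridine should give the 3-iodo lactone F4. B-alkyl Suzuki–Miyaura coupling of F4 with 9-(4-methylpent-3-en-1-yl)-9-borabicyclo[3.3.1]nonane F5 (from 4-methylpenta-1,3-diene and 9-BBN; Pd(dppf)Cl2, AsPh3, K3PO4) comes back to the route at 19.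

Step 9. Transmetalation of the hindered geminal boryl zirconium alkene to palladium may be too slow, so that protonolysis to the simple alkenylboronate or homocoupling takes over. The fallback sets out from 14 and swaps the polarity of the coupling. Hydrozirconation as before and cleavage of the C–Zr bond with N-bromosuccinimide should give (E)-2-(1-bromo-5-methylhexa-1,4-dien-1-yl)-4,4,5,5-tetramethyl-1,3,2-dioxaborolane F6. A base-free Stille coupling of the C–Br bond with tributyl(vinyl)stannane (Pd(PPh3)4, CuI, DMF) leaves the boronate alone and comes back to the route at 16.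

Step 5. The enzyme may discriminate poorly between the two acetates, hydrolyse both, or the monoacetate may scramble by acyl migration between the two oxygens. The fallback sets out from 8 and uses the thermodynamic preference of the enal instead. Methanolysis (K2CO3, MeOH) should give 2-[(Z)-6-(tert-butyldimethylsilyloxy)-4-methylhex-4-en-1-ylidene]propane-1,3-diol F7. Mono-oxidation with MnO2 and equilibration to the more stable isomer, formyl trans to the chain, should give (2E,6Z)-8-(tert-butyldimethylsilyloxy)-2-(hydroxymethyl)-6-methylocta-2,6-dienal F8. Acetylation (Ac2O, pyridine) comes back to the route at 10.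

**Further compounds**

F1 | step 10 | [(2E,6Z)-8-(tert-butyldimethylsilyloxy)-2-[(1S)-1-hydroxybut-3-en-1-yl]-6-methylocta-2,6-dien-1-yl] acetate | CC(=O)OC/C(=C\CC/C(C)=C\CO[Si](C)(C)C(C)(C)C)[C@@H](O)CC=C
F2 | step 10 | (1S)-1-[(2E,6Z)-1-acetoxy-8-(tert-butyldimethylsilyloxy)-6-methylocta-2,6-dien-2-yl]but-3-en-1-yl prop-2-enoate | CC(=O)OC/C(=C\CC/C(C)=C\CO[Si](C)(C)C(C)(C)C)[C@@H](OC(=O)C=C)CC=C
F3 | step 10 | [(2E,6Z)-8-(tert-butyldimethylsilyloxy)-6-methyl-2-[(2S)-6-oxo-3,6-dihydro-2H-pyran-2-yl]octa-2,6-dien-1-yl] acetate | CC(=O)OC/C(=C\CC/C(C)=C\CO[Si](C)(C)C(C)(C)C)[C@@H]1CC=CC(=O)O1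
F4 | step 10 | [(2E,6Z)-8-(tert-butyldimethylsilyloxy)-2-[(2S)-5-iodo-6-oxo-3,6-dihydro-2H-pyran-2-yl]-6-methylocta-2,6-dien-1-yl] acetate | CC(=O)OC/C(=C\CC/C(C)=C\CO[Si](C)(C)C(C)(C)C)[C@@H]1CC=C(I)C(=O)O1
F5 | step 10 | 9-(4-methylpent-3-en-1-yl)-9-borabicyclo[3.3.1]nonane | CC(C)=CCCB1C2CCCC1CCC2
F6 | step 9 | (E)-2-(1-bromo-5-methylhexa-1,4-dien-1-yl)-4,4,5,5-tetramethyl-1,3,2-dioxaborolane | CC(C)=CC/C=C(/Br)B1OC(C)(C)C(C)(C)O1
F7 | step 5 | 2-[(Z)-6-(tert-butyldimethylsilyloxy)-4-methylhex-4-en-1-ylidene]propane-1,3-diol | OCC(CO)=CCC/C(C)=C\CO[Si](C)(C)C(C)(C)C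
F8 | step 5 | (2E,6Z)-8-(tert-butyldimethylsilyloxy)-2-(hydroxymethyl)-6-methylocta-2,6-dienal | OC/C(C=O)=C\CC/C(C)=C\CO[Si](C)(C)C(C)(C)C
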